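**Plan** (target numbered as a 6-oxabicyclo[3.2.1]octane-7,8-dione: C1 prenyl bridgehead, C2, C3 prenyl, C4 CMe2, C5 acyl bridgehead, O6, C7 lactone C=O, C8 ketone)
- Retrosynthetic cuts, in order: the C1 prenyl group back to an allyl group; the C4–C5 bond; the C5–acyl bond; the O6–C5 and O6–C7 bonds of the lactone; the C1–allyl and C1–C2 bonds, leading to methyl acetoacetate and (R)-lavandulol.
- Enabling feature: C5 is the shared α-carbon of the C8 ketone and the side-chain ketone and also carries O6 of the five-membered lactone ring (C5–O6–C7–C1–C8). In the monocyclic acyl tetronic acid it is therefore a flat, nucleophilic enol carbon, and C2–C3–C4 with the C3 prenyl group is a lavandulyl chain on C1 whose isopropenyl carbon becomes the C4 cation, 1,3 to C5 across C8.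
- Forward order: the chain is assembled on methyl acetoacetate (lavandulyl, then allyl); the lactone ring is closed by enolate hydroxylation and lactonisation; C5 is acylated; the six-membered carbocycle is closed by the cation–enol cyclisation; the allyl group is then converted to prenyl.
- Stereochemistry: C3 comes from (R)-lavandulol; C1 from allylation of a valinate enamine; C5 is fixed by the bridge, with the C3 prenyl group equatorial in the chair; the side-chain centre comes from (R)-2-methylbutanoic acid.
- Helper: the C1 prenyl group is carried as allyl through the acid step, so that the isopropenyl group is the only alkene that can give a cation within reach of C5.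

Key step: step 8

Remark (assumption): (R)-(−)-lavandulol and (R)-2-methylbutanoic acid are taken as commercial single enantiomers; tert-butyl D-valinate is used as the free base from its commercial hydrochloride.

Step 1
Reactants: 1 (R)-(−)-lavandulol
Product: 2 (3R)-3-(iodomethyl)-2,6-dimethylhepta-1,5-diene [(R)-lavandulyl iodide]
Conditions: PPh3, I2, imidazole, CH2Cl2, 0 °C → rt, dark
Reagents that add atoms: iodine, II
Why: Appel-type iodination of a primary alcohol by SN2 at CH2 under neutral conditions, so the adjacent stereocentre and both alkenes should be untouched.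

Step 2
Reactants: 2 (R)-lavandulyl iodide; 3 methyl acetoacetate
Product: 4 methyl (4S)-2-acetyl-7-methyl-4-(prop-1-en-2-yl)oct-6-enoate (both C2 epimers)
Conditions: NaH, THF/DMF, 0 °C; then 2, 60 °C
Reagents that add atoms: none
Why: Acetoacetic ester alkylation of the soft sodium enolate with a primary iodide; the new C2 centre is formed unselectively, which does not matter because it is planarised in steps 3 and 4.

Step 3
Reactants: 4 keto ester; 5 tert-butyl D-valinate
Product: 6 methyl (2Z)-3-{[(2R)-1-tert-butoxy-3-methyl-1-oxobutan-2-yl]amino}-2-[(2S)-5-methyl-2-(prop-1-en-2-yl)hex-4-en-1-yl]but-2-enoate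
Conditions: BF3·OEt2 (cat.), benzene, reflux, Dean–Stark
Reagents that add atoms: none
Why: Condensation of a β-keto ester with a primary amine gives the hydrogen-bonded (Z)-enamino ester (vinylogous carbamate); the valine and lavandulyl centres are not involved.

Step 4
Reactants: 6 enamino ester
Product: 9 methyl (2S,4S)-2-acetyl-7-methyl-2-(prop-2-en-1-yl)-4-(prop-1-en-2-yl)oct-6-enoate, via lithium aza-enolate 7 (not isolated), via allylated ketimine 8 (not isolated)
Conditions: LiN(i-Pr)2, toluene, −78 °C; HMPA, allyl bromide, −78 → −55 °C; then 1 M HCl, THF, rt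
Reagents that add atoms: allyl bromide, C=CCBr; water, O
Why: Asymmetric alkylation of a lithiated chiral enamino ester, in which lithium is held by the enamide nitrogen and the valinate carbonyl so that the isopropyl group determines which face the HMPA-ligated metal screens, and allyl bromide enters from the other, which is expected to set the quaternary C2 as S (the facial sense depends on the lithium ligands and is treated as a risk below); hydrolysis of the ketimine returns the auxiliary.

Step 5
Reactants: 9 quaternary keto ester
Product: 11 (3S)-3-[(2S)-5-methyl-2-(prop-1-en-2-yl)hex-4-en-1-yl]-3-(prop-2-en-1-yl)furan-2,4(3H,5H)-dione, via hydroxy ketone 10 (not isolated)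
Conditions: KN(SiMe3)2, THF, −78 °C; (±)-trans-2-(phenylsulfonyl)-3-phenyloxaziridine, −78 °C; then TsOH·H2O, −78 → 40 °C
Reagents that add atoms: (±)-trans-2-(phenylsulfonyl)-3-phenyloxaziridine, O=S(=O)(c1ccccc1)N1OC1c1ccccc1
Why: The acetyl CH3 is the only enolisable position, its potassium enolate is hydroxylated by the N-sulfonyloxaziridine (Davis oxidation), and the cold acid quench avoids free methoxide (retro-Claisen) while catalysing the 5-exo-trig lactonisation onto the methyl ester; no stereocentre is touched.

Step 6
Reactants: 12 (R)-2-methylbutanoic acid; 13 1H-benzotriazole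
Product: 14 1-[(2R)-2-methylbutanoyl]-1H-benzotriazole
Conditions: SOCl2, 1H-benzotriazole (excess), CH2Cl2, rt
Reagents that add atoms: none
Why: N-Acylbenzotriazole formation through in situ activation with thionyl chloride gives a neutral, crystalline acyl donor that is much less prone to ketene formation than the acid chloride, so the α-stereocentre should be kept.

Step 7
Reactants: 11 furan-2,4-dione; 14 N-acylbenzotriazole
Product: 15 (3S)-4-hydroxy-5-[(2R)-2-methylbutanoyl]-3-[(2S)-5-methyl-2-(prop-1-en-2-yl)hex-4-en-1-yl]-3-(prop-2-en-1-yl)furan-2(3H)-one (enol form of the 5-acyl furan-2,4-dione)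
Conditions: MgBr2·OEt2, i-Pr2NEt, CH2Cl2, 0 °C → rt; then 1 M HCl
Reagents that add atoms: none
Why: Soft-enolisation C-acylation (Claisen-type 1,3-diketone synthesis) at the only enolisable carbon, the O-bearing CH2 next to the ring ketone; the product is held as its magnesium chelate, which should prevent a second acylation and protect the side-chain stereocentre from enolisation.

Step 8
Reactants: 15 acyl tetronic acid
Product: 17 (1S,3S,5S)-4,4-dimethyl-5-[(2R)-2-methylbutanoyl]-3-(3-methylbut-2-en-1-yl)-1-(prop-2-en-1-yl)-6-oxabicyclo[3.2.1]octane-7,8-dione, via tertiary C4 cation 16 (not isolated)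
Conditions: HCO2H (neat, ca. 0.02 M), rt, dark
Reagents that add atoms: none
Why: Formic acid should protonate the isopropenyl group in the Markovnikov sense to the tertiary cation 16 at the future C4, and the enol carbon C5 of the acyl tetronic acid (central carbon of the C8/side-chain 1,3-diketone) attacks it, joining two fully substituted carbons and giving the diketone after proton loss. The closest known reaction type is the formic acid-mediated biomimetic cation–enol cyclisation (a polar Conia-ene equivalent, formal Markovnikov hydroalkylation) that closes the bridgehead–CMe2 bond of bicyclic polyprenylated acylphloroglucinol cores. The new bond closes the six-membered carbocycle C1–C2–C3–C4–C5–C8 (and with it the seven-membered ring through O6–C7) by attack on the internal carbon of the former isopropenyl group, 6-exo with respect to that alkene, through a chair. C5 is the only new stereocentre and is set by the tether: the three-carbon chain leaves C1 on one face of the flat lactone ring and can reach only that face of C5, so the acyl group ends exo and C5 is S, while the (R)-lavandulol-derived C3 prenyl group sits equatorial in the chair, the matched case for (S)-C1. The step needs C- over O-alkylation and a cation at C4 only: O-attack by the enol oxygen on C8 gives a tertiary alkyl vinylogous ester that should re-ionise in formic acid whereas the C–C bond is irreversible, the allyl group on C1 cannot be protonated to a cation within reach of C5, and the cation from the C3 prenyl group could reach C5 only through an eight-membered ring. Any acid-induced scrambling at C3 through the tetrasubstituted alkene would be funnelled by the same chair to the equatorial isomer.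

Step 9
Reactants: 17 allyl bicycle
Product: 18 (1S,3S,5S)-4,4-dimethyl-5-[(2R)-2-methylbutanoyl]-1,3-bis(3-methylbut-2-en-1-yl)-6-oxabicyclo[3.2.1]octane-7,8-dione (target)
Conditions: second-generation Grubbs catalyst (H2IMes)(PCy3)Cl2Ru=CHPh (cat.), 2-methyl-2-butene, CH2Cl2, 40 °C
Reagents that add atoms: 2-methyl-2-butene, CC=C(C)C
Why: Olefin cross-metathesis with excess 2-methyl-2-butene converts the monosubstituted allyl group into a prenyl group with loss of propene; the trisubstituted C3 prenyl group, the hindered ketones and all stereocentres should be unaffected.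

**Compound list**
1 | (R)-(−)-lavandulol, (2R)-5-methyl-2-(prop-1-en-2-yl)hex-4-en-1-ol | OC[C@H](CC=C(C)C)C(C)=C | starting material
2 | (3R)-3-(iodomethyl)-2,6-dimethylhepta-1,5-diene | IC[C@H](CC=C(C)C)C(C)=C | intermediate
3 | methyl acetoacetate | COC(=O)CC(C)=O | starting material
4 | methyl (4S)-2-acetyl-7-methyl-4-(prop-1-en-2-yl)oct-6-enoate (C2 epimers) | COC(=O)C(C[C@H](CC=C(C)C)C(C)=C)C(C)=O | intermediate
5 | tert-butyl D-valinate | CC(C)[C@@H](N)C(=O)OC(C)(C)C | starting material
6 | methyl (2Z)-3-{[(2R)-1-tert-butoxy-3-methyl-1-oxobutan-2-yl]amino}-2-[(2S)-5-methyl-2-(prop-1-en-2-yl)hex-4-en-1-yl]but-2-enoate | C/C(N[C@H](C(C)C)C(=O)OC(C)(C)C)=C(\C[C@H](CC=C(C)C)C(C)=C)C(=O)OC | intermediate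
7 | lithium aza-enolate of 6 (N-lithio enamino ester) | C/C(N([Li])[C@H](C(C)C)C(=O)OC(C)(C)C)=C(\C[C@H](CC=C(C)C)C(C)=C)C(=O)OC | intermediate
8 | N-[(R)-valine tert-butyl ester] ketimine of 9 | CC(=N[C@H](C(C)C)C(=O)OC(C)(C)C)[C@](CC=C)(C[C@H](CC=C(C)C)C(C)=C)C(=O)OC | intermediate
9 | methyl (2S,4S)-2-acetyl-7-methyl-2-(prop-2-en-1-yl)-4-(prop-1-en-2-yl)oct-6-enoate | COC(=O)[C@@](CC=C)(C[C@H](CC=C(C)C)C(C)=C)C(C)=O | intermediate
10 | methyl (2S,4S)-2-(2-hydroxyacetyl)-7-methyl-2-(prop-2-en-1-yl)-4-(prop-1-en-2-yl)oct-6-enoate | COC(=O)[C@@](CC=C)(C[C@H](CC=C(C)C)C(C)=C)C(=O)CO | intermediate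
11 | (3S)-3-[(2S)-5-methyl-2-(prop-1-en-2-yl)hex-4-en-1-yl]-3-(prop-2-en-1-yl)furan-2,4(3H,5H)-dione | C1OC(=O)[C@@](CC=C)(C[C@H](CC=C(C)C)C(C)=C)C1=O | intermediate
12 | (R)-2-methylbutanoic acid | CC[C@@H](C)C(=O)O | starting material
13 | 1H-benzotriazole | c1ccc2[nH]nnc2c1 | starting material
14 | 1-[(2R)-2-methylbutanoyl]-1H-benzotriazole | CC[C@@H](C)C(=O)n1nnc2ccccc21 | intermediate
15 | (3S)-4-hydroxy-5-[(2R)-2-methylbutanoyl]-3-[(2S)-5-methyl-2-(prop-1-en-2-yl)hex-4-en-1-yl]-3-(prop-2-en-1-yl)furan-2(3H)-one | CC[C@@H](C)C(=O)C1=C(O)[C@](CC=C)(C[C@H](CC=C(C)C)C(C)=C)C(=O)O1 | intermediate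
16 | tertiary cation from protonation of the isopropenyl group of 15 | CC[C@@H](C)C(=O)C1=C(O)[C@](CC=C)(C[C@H](CC=C(C)C)[C+](C)C)C(=O)O1 | intermediate
17 | (1S,3S,5S)-4,4-dimethyl-5-[(2R)-2-methylbutanoyl]-3-(3-methylbut-2-en-1-yl)-1-(prop-2-en-1-yl)-6-oxabicyclo[3.2.1]octane-7,8-dione | CC[C@@H](C)C(=O)[C@@]12OC(=O)[C@@](CC=C)(C[C@H](CC=C(C)C)C1(C)C)C2=O | intermediate
18 | (1S,3S,5S)-4,4-dimethyl-5-[(2R)-2-methylbutanoyl]-1,3-bis(3-methylbut-2-en-1-yl)-6-oxabicyclo[3.2.1]octane-7,8-dione | CC[C@@H](C)C(=O)[C@@]12OC(=O)[C@@](CC=C(C)C)(C[C@H](CC=C(C)C)C1(C)C)C2=O | target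

**Step count:** 9 steps in total; the longest linear sequence is 8 steps (1, 2, 3, 4, 5, 7, 8, 9), with step 6 as a one-step side branch.

**Steps most likely to fail**

Step 8. The C4 cation, or the cation formed by protonation of the C3 prenyl group, may be diverted into ring closure between the prenyl and isopropenyl groups (lavandulyl-to-cyclolavandulyl cyclisation), into elimination with double-bond migration, or into O-alkylation that does not revert. The fallback sets out from 15 and changes the activation from protonation to a metal electrophile that selects the unhindered 1,1-disubstituted alkene. Treatment with Hg(OTf)2·PhNMe2 in MeNO2 at −20 °C should give carbomercuration with C5 opening the mercurinium ion at the tertiary carbon, and NaCl work-up would give the chloromercurio compound (1S,3S,5S)-4-[(chloromercurio)methyl]-4-methyl-5-[(2R)-2-methylbutanoyl]-3-(3-methylbut-2-en-1-yl)-1-(prop-2-en-1-yl)-6-oxabicyclo[3.2.1]octane-7,8-dione F1 (C4 epimers, inconsequential). Radical demercuration with Bu3SnH and AIBN in toluene would turn the CH2HgCl group into the second methyl group and return to the route at 17.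

Step 4. The facial selectivity in the alkylation of the lithiated enamine may be poor or reversed, since the α-substituent is far larger than in the model cases. The fallback sets out from 4 and replaces the covalent auxiliary by catalyst control: a Tsuji–Trost asymmetric allylic alkylation of the enolate of 4 with allyl acetate, Pd2(dba)3·CHCl3, the C2-symmetric diphosphine from trans-1,2-diaminocyclohexane and 2-(diphenylphosphino)benzoic acid, and tetramethylguanidine in toluene at 0 °C. The ligand enantiomer would be chosen to give the (2S) centre, and the C2 epimers, being diastereomers, can be separated by chromatography. This returns to the route at 9 and makes no new compound (F0).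

Step 7. O-acylation of the enolate, double acylation, or racemisation of the acyl donor through ketene formation under amine base may occur. The fallback sets out from 9 and reverses the order of acylation and ring closure. The kinetic lithium enolate of the methyl ketone (LiN(SiMe3)2, 2 equiv, THF, −78 °C) would be acylated with 14 to give the diketone methyl (2S,4S)-7-methyl-2-[(4R)-4-methyl-3-oxohexanoyl]-2-(prop-2-en-1-yl)-4-(prop-1-en-2-yl)oct-6-enoate F2. Hydroxylation of its enol at the central carbon with the same oxaziridine (Cs2CO3 cat., THF, 0 °C) would give methyl (2S,4S)-2-[(4R)-2-hydroxy-4-methyl-3-oxohexanoyl]-7-methyl-2-(prop-2-en-1-yl)-4-(prop-1-en-2-yl)oct-6-enoate F3 (carbinol epimers), which should lactonise on treatment with TsOH with loss of methanol and return to the route at 15.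

Further compounds
F1 | step 8 | (1S,3S,5S)-4-[(chloromercurio)methyl]-4-methyl-5-[(2R)-2-methylbutanoyl]-3-(3-methylbut-2-en-1-yl)-1-(prop-2-en-1-yl)-6-oxabicyclo[3.2.1]octane-7,8-dione (C4 epimers) | CC[C@@H](C)C(=O)[C@@]12OC(=O)[C@@](CC=C)(C[C@H](CC=C(C)C)C1(C)C[Hg]Cl)C2=O
F0 | step 4 | none | none
F2 | step 7 | methyl (2S,4S)-7-methyl-2-[(4R)-4-methyl-3-oxohexanoyl]-2-(prop-2-en-1-yl)-4-(prop-1-en-2-yl)oct-6-enoate | CC[C@@H](C)C(=O)CC(=O)[C@](CC=C)(C[C@H](CC=C(C)C)C(C)=C)C(=O)OC
F3 | step 7 | methyl (2S,4S)-2-[(4R)-2-hydroxy-4-methyl-3-oxohexanoyl]-7-methyl-2-(prop-2-en-1-yl)-4-(prop-1-en-2-yl)oct-6-enoate (carbinol epimers) | CC[C@@H](C)C(=O)C(O)C(=O)[C@](CC=C)(C[C@H](CC=C(C)C)C(C)=C)C(=O)OC
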